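**Plan**
- Retrosynthesis: after removal of the three benzyl ethers and the 7-O-methyl group, ring A is cut at C5–C6, the acetyl side arm at C7–C8, the 4-pyrone (ring C) at C4–C4a and O1–C2, and the ring B keto ester at C2–C3.
- Enabling feature (flavone numbering): ring A carries oxygen on C5, C7 and C8a in the alternating acetate pattern plus a methoxy group on C8. C5, C6/C7 and C8 therefore correspond to an ester carbon, a methyl ketone and a methoxymethine held on a 4-pyrone.
- Forward: ring B is bought; a glycolate aldol makes C2–C3; the derived β-chloroacryloyl chloride acylates methyl 4-methoxyacetoacetate and closes ring C; lateral acetylation adds C6/C7; a Dieckmann fold closes ring A; 7-O-methylation and hydrogenolysis finish.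
- Stereochemistry: the target has no stereocentre; those that appear on the way are racemic and are erased by oxidation, chlorination or aromatisation.

Key step: step 9

Remark: flavone numbering (O1, C2 to C8a, primes for ring B) is also used for the pyrone intermediates; the chloroalkenes are carried as E/Z mixtures because both isomers should converge in the pyrone closure.

**Route**

Step 1
Reactants: 1 2,4-dihydroxy-5-methoxybenzaldehyde
Product: 2 2,4-bis(benzyloxy)-5-methoxybenzaldehyde
Conditions: BnBr (2.5 equiv), K2CO3, DMF, 60 °C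
Reagents that add atoms: benzyl bromide, BrCc1ccccc1
Why: Williamson O-benzylation of both phenols, where excess halide and warm DMF should overcome the hydrogen-bonded ortho hydroxyl while the aldehyde is untouched.

Step 2
Reactants: 3 benzyl alcohol; 4 tert-butyl bromoacetate
Product: 5 tert-butyl 2-(benzyloxy)acetate
Conditions: NaH, THF, 0 °C to rt
Reagents that add atoms: none
Why: Williamson ether synthesis by SN2 attack of sodium benzyloxide on the activated primary bromide, with the tert-butyl ester resisting transesterification.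

Step 3
Reactants: 2 2,4-bis(benzyloxy)-5-methoxybenzaldehyde; 5 tert-butyl 2-(benzyloxy)acetate
Product: 6 tert-butyl 2-(benzyloxy)-3-[2,4-bis(benzyloxy)-5-methoxyphenyl]-3-hydroxypropanoate (racemic syn/anti mixture)
Conditions: LiN(iPr)2, 5, THF, −78 °C; then 2; AcOH quench at −78 °C
Reagents that add atoms: none
Why: aldol addition of the lithium glycolate enolate to the non-enolisable aldehyde forms C2–C3 with the C3 oxygen already in place; the two new stereocentres are not controlled because both are destroyed in steps 4 and 5.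

Step 4
Reactants: 6 tert-butyl 2-(benzyloxy)-3-[2,4-bis(benzyloxy)-5-methoxyphenyl]-3-hydroxypropanoate
Product: 7 tert-butyl 2-(benzyloxy)-3-[2,4-bis(benzyloxy)-5-methoxyphenyl]-3-oxopropanoate (racemic)
Conditions: Dess–Martin periodinane, CH2Cl2, 0 °C to rt
Reagents that add atoms: none
Why: Dess–Martin oxidation of the benzylic secondary alcohol to the aryl ketone under near-neutral conditions that should spare the tert-butyl ester and the benzyl ethers.

Step 5
Reactants: 7 tert-butyl 2-(benzyloxy)-3-[2,4-bis(benzyloxy)-5-methoxyphenyl]-3-oxopropanoate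
Product: 8 tert-butyl 2-(benzyloxy)-3-[2,4-bis(benzyloxy)-5-methoxyphenyl]-3-chloroprop-2-enoate (E/Z mixture)
Conditions: Ph3PCl2, Et3N, CH2Cl2, 0 °C to rt
Reagents that add atoms: dichlorotriphenylphosphorane, ClP(Cl)(c1ccccc1)(c1ccccc1)c1ccccc1
Why: Appel-type deoxychlorination of the β-keto ester enol through an enoxyphosphonium salt and addition–elimination by chloride, kept basic by Et3N so that the tert-butyl ester survives.

Step 6
Reactants: 8 tert-butyl 2-(benzyloxy)-3-[2,4-bis(benzyloxy)-5-methoxyphenyl]-3-chloroprop-2-enoate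
Product: 9 2-(benzyloxy)-3-[2,4-bis(benzyloxy)-5-methoxyphenyl]-3-chloroprop-2-enoic acid (E/Z mixture)
Conditions: CF3CO2H, CH2Cl2, 0 °C to rt
Reagents that add atoms: none
Why: acidolysis of the tert-butyl ester with loss of isobutene frees the acid without any nucleophile that could attack the β-chloro carbon, and the ester-conjugated enol ether should resist protonation.

Step 7
Reactants: 9 2-(benzyloxy)-3-[2,4-bis(benzyloxy)-5-methoxyphenyl]-3-chloroprop-2-enoic acid; 10 methyl 4-methoxyacetoacetate
Product: 13 methyl 5-(benzyloxy)-6-[2,4-bis(benzyloxy)-5-methoxyphenyl]-2-(methoxymethyl)-4-oxo-4H-pyran-3-carboxylate, via acid chloride 11 (not isolated), via triketo ester 12 (not isolated)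
Conditions: (COCl)2, cat. DMF, CH2Cl2, 0 °C to rt, evaporate; then 10, MgCl2, Et3N, MeCN, 0 °C to rt, then 50 °C
Reagents that add atoms: oxalyl chloride, O=C(Cl)C(Cl)=O (its chlorine is found only in 11, not in 13)
Why: C-acylation of the magnesium enolate of the β-keto ester by an acid chloride that cannot form a ketene makes C4–C4a, and the ketone enol oxygen then displaces the vinylic chloride by 6-endo oxa-Michael addition–elimination to close the 4-pyrone (O1–C2).

Step 8
Reactants: 13 methyl 5-(benzyloxy)-6-[2,4-bis(benzyloxy)-5-methoxyphenyl]-2-(methoxymethyl)-4-oxo-4H-pyran-3-carboxylate; 14 N-methoxy-N-methylacetamide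
Product: 15 methyl 5-(benzyloxy)-6-[2,4-bis(benzyloxy)-5-methoxyphenyl]-2-(1-methoxy-2-oxopropyl)-4-oxo-4H-pyran-3-carboxylate (racemic)
Conditions: LiN(SiMe3)2 (1.1 equiv), THF, −78 °C; then 14, −78 to −20 °C; AcOH quench
Reagents that add atoms: none
Why: lateral (vinylogous) deprotonation of the 2-alkyl-4-pyrone and C-acylation by the N-methoxy-N-methylamide make C7–C8; the chelated tetrahedral adduct releases the methyl ketone only on quench, which should prevent over-addition and premature ring closure, and the new C8 centre is racemic and is erased in step 9.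

Step 9
Reactants: 15 methyl 5-(benzyloxy)-6-[2,4-bis(benzyloxy)-5-methoxyphenyl]-2-(1-methoxy-2-oxopropyl)-4-oxo-4H-pyran-3-carboxylate
Product: 16 3-(benzyloxy)-2-[2,4-bis(benzyloxy)-5-methoxyphenyl]-5,7-dihydroxy-8-methoxy-4H-chromen-4-one
Conditions: LiN(iPr)2 (3.5 equiv), THF, −78 to 0 °C; then 1 M HCl
Reagents that add atoms: none
Why: The amide base first removes the doubly activated C8–H and then a proton of the acetyl methyl group, and the terminal carbon C6 of this dianion adds to the ester carbonyl C5 on C4a with loss of methoxide. This is an intramolecular Claisen (Dieckmann) condensation of the kind known for folding pyrone-masked polyketo esters into resorcinols and acylphloroglucinols. Ring A closes in a 6-(enolendo)-exo-trig mode, since both C6 and C7 of the reacting enolate lie in the new ring. No stereocentre is formed, and the racemic C8 centre disappears when the triketone tautomerises to the aromatic 5,7-diol. The step needs carbon rather than oxygen acylation and an intact pyrone: full double deprotonation makes C6 the most basic and nucleophilic site, and the hindered non-nucleophilic base should not add to C2 or C8a. Because O1 is already bonded to C8a, only the 5,7-dihydroxy-8-methoxy pattern can result.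

Step 10
Reactants: 16 3-(benzyloxy)-2-[2,4-bis(benzyloxy)-5-methoxyphenyl]-5,7-dihydroxy-8-methoxy-4H-chromen-4-one
Product: 17 3-(benzyloxy)-2-[2,4-bis(benzyloxy)-5-methoxyphenyl]-5-hydroxy-7,8-dimethoxy-4H-chromen-4-one
Conditions: MeI (1.1 equiv), K2CO3 (1.2 equiv), acetone, rt
Reagents that add atoms: iodomethane, CI
Why: regioselective Williamson methylation of the more acidic 7-hydroxyl (vinylogous acid of the C4 carbonyl), while the 5-hydroxyl is held in a hydrogen bond to C4=O and should stay free with one equivalent of halide.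

Step 11
Reactants: 17 3-(benzyloxy)-2-[2,4-bis(benzyloxy)-5-methoxyphenyl]-5-hydroxy-7,8-dimethoxy-4H-chromen-4-one
Product: 18 3,5-dihydroxy-2-(2,4-dihydroxy-5-methoxyphenyl)-7,8-dimethoxy-4H-chromen-4-one (CNP0319239.0)
Conditions: H2 (1 atm), Pd/C, EtOAc–MeOH, rt
Reagents that add atoms: none
Why: catalytic hydrogenolysis of the three benzyl ethers, under which the methyl ethers and the flavonol C2=C3 bond are expected to survive.

**Compound list**
1 | 2,4-dihydroxy-5-methoxybenzaldehyde | COc1cc(C=O)c(O)cc1O | starting material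
2 | 2,4-bis(benzyloxy)-5-methoxybenzaldehyde | COc1cc(C=O)c(OCc2ccccc2)cc1OCc1ccccc1 | intermediate
3 | benzyl alcohol | OCc1ccccc1 | starting material
4 | tert-butyl bromoacetate | CC(C)(C)OC(=O)CBr | starting material
5 | tert-butyl 2-(benzyloxy)acetate | CC(C)(C)OC(=O)COCc1ccccc1 | intermediate
6 | tert-butyl 2-(benzyloxy)-3-[2,4-bis(benzyloxy)-5-methoxyphenyl]-3-hydroxypropanoate (racemic, syn/anti mixture) | COc1cc(C(O)C(OCc2ccccc2)C(=O)OC(C)(C)C)c(OCc2ccccc2)cc1OCc1ccccc1 | intermediate
7 | tert-butyl 2-(benzyloxy)-3-[2,4-bis(benzyloxy)-5-methoxyphenyl]-3-oxopropanoate (racemic) | COc1cc(C(=O)C(OCc2ccccc2)C(=O)OC(C)(C)C)c(OCc2ccccc2)cc1OCc1ccccc1 | intermediate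
8 | tert-butyl 2-(benzyloxy)-3-[2,4-bis(benzyloxy)-5-methoxyphenyl]-3-chloroprop-2-enoate (alkene geometry not controlled) | COc1cc(C(Cl)=C(OCc2ccccc2)C(=O)OC(C)(C)C)c(OCc2ccccc2)cc1OCc1ccccc1 | intermediate
9 | 2-(benzyloxy)-3-[2,4-bis(benzyloxy)-5-methoxyphenyl]-3-chloroprop-2-enoic acid (alkene geometry not controlled) | COc1cc(C(Cl)=C(OCc2ccccc2)C(=O)O)c(OCc2ccccc2)cc1OCc1ccccc1 | intermediate
10 | methyl 4-methoxyacetoacetate (methyl 4-methoxy-3-oxobutanoate) | COCC(=O)CC(=O)OC | starting material
11 | 2-(benzyloxy)-3-[2,4-bis(benzyloxy)-5-methoxyphenyl]-3-chloroprop-2-enoyl chloride | COc1cc(C(Cl)=C(OCc2ccccc2)C(Cl)=O)c(OCc2ccccc2)cc1OCc1ccccc1 | intermediate (not isolated)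
12 | methyl 4-(benzyloxy)-5-[2,4-bis(benzyloxy)-5-methoxyphenyl]-5-chloro-2-(methoxyacetyl)-3-oxopent-4-enoate (drawn as keto form) | COCC(=O)C(C(=O)OC)C(=O)C(OCc1ccccc1)=C(Cl)c1cc(OC)c(OCc2ccccc2)cc1OCc1ccccc1 | intermediate (not isolated)
13 | methyl 5-(benzyloxy)-6-[2,4-bis(benzyloxy)-5-methoxyphenyl]-2-(methoxymethyl)-4-oxo-4H-pyran-3-carboxylate | COCc1oc(-c2cc(OC)c(OCc3ccccc3)cc2OCc2ccccc2)c(OCc2ccccc2)c(=O)c1C(=O)OC | intermediate
14 | N-methoxy-N-methylacetamide | CC(=O)N(C)OC | starting material
15 | methyl 5-(benzyloxy)-6-[2,4-bis(benzyloxy)-5-methoxyphenyl]-2-(1-methoxy-2-oxopropyl)-4-oxo-4H-pyran-3-carboxylate (racemic) | COC(=O)c1c(C(OC)C(C)=O)oc(-c2cc(OC)c(OCc3ccccc3)cc2OCc2ccccc2)c(OCc2ccccc2)c1=O | intermediate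
16 | 3-(benzyloxy)-2-[2,4-bis(benzyloxy)-5-methoxyphenyl]-5,7-dihydroxy-8-methoxy-4H-chromen-4-one | COc1cc(-c2oc3c(OC)c(O)cc(O)c3c(=O)c2OCc2ccccc2)c(OCc2ccccc2)cc1OCc1ccccc1 | intermediate
17 | 3-(benzyloxy)-2-[2,4-bis(benzyloxy)-5-methoxyphenyl]-5-hydroxy-7,8-dimethoxy-4H-chromen-4-one | COc1cc(-c2oc3c(OC)c(OC)cc(O)c3c(=O)c2OCc2ccccc2)c(OCc2ccccc2)cc1OCc1ccccc1 | intermediate
18 | 3,5-dihydroxy-2-(2,4-dihydroxy-5-methoxyphenyl)-7,8-dimethoxy-4H-chromen-4-one | COc1cc(-c2oc3c(OC)c(OC)cc(O)c3c(=O)c2O)c(O)cc1O | target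

**Count**
Total steps: 11. Longest linear sequence: 10 steps (steps 1 and 3 to 11 from aldehyde 1; step 2 is a one-step side branch).

**Steps most likely to fail**

Step 9 (ring A closure). If the second deprotonation is incomplete, the C7 enolate oxygen may attack the ester and give an enol lactone, or the base may open the pyrone. The fallback sets out from 15 and returns at 16. Treatment of 15 with tBuMe2SiOSO2CF3 and Et3N in CH2Cl2 should cap O7 as the silyl enol ether methyl 5-(benzyloxy)-6-[2,4-bis(benzyloxy)-5-methoxyphenyl]-2-[2-(tert-butyldimethylsilyloxy)-1-methoxyprop-1-en-1-yl]-4-oxo-4H-pyran-3-carboxylate F1. One deprotonation of its allylic methyl group with LiN(iPr)2 then gives a vinylogous enolate that can acylate only through C6. This should close ring A to 3-(benzyloxy)-2-[2,4-bis(benzyloxy)-5-methoxyphenyl]-7-(tert-butyldimethylsilyloxy)-5-hydroxy-8-methoxy-4H-chromen-4-one F2, and Bu4NF removes the silyl group to give 16.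

Step 8 (lateral acetylation). The stabilised pyrone dienolate may be too weak a nucleophile for the amide, or proton transfer to the amide may return 13. The fallback sets out from 13 and returns at 15. The same lithium dienolate is added to acetaldehyde at −78 °C, a far stronger electrophile, and quenched cold with AcOH to avoid lactonisation onto the ester. This should give methyl 5-(benzyloxy)-6-[2,4-bis(benzyloxy)-5-methoxyphenyl]-2-(2-hydroxy-1-methoxypropyl)-4-oxo-4H-pyran-3-carboxylate F3 as a diastereomer mixture, and Dess–Martin oxidation of the secondary alcohol gives 15.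

Step 5 (chlorination). Enolisation of the hindered, electron-rich aryl ketone may be slow, so chlorination could stall or liberated HCl could cleave the tert-butyl ester. The fallback sets out from 7 and returns at 13, with a sulfonate in place of chloride as the leaving group. The sodium enolate of 7 (NaH, THF) is trapped with PhN(SO2CF3)2 to give the enol triflate tert-butyl 2-(benzyloxy)-3-[2,4-bis(benzyloxy)-5-methoxyphenyl]-3-(trifluoromethylsulfonyloxy)prop-2-enoate F4. CF3CO2H frees the acid 2-(benzyloxy)-3-[2,4-bis(benzyloxy)-5-methoxyphenyl]-3-(trifluoromethylsulfonyloxy)prop-2-enoic acid F5, and (COCl)2 gives the acid chloride 2-(benzyloxy)-3-[2,4-bis(benzyloxy)-5-methoxyphenyl]-3-(trifluoromethylsulfonyloxy)prop-2-enoyl chloride F6. Acylation of 10 with MgCl2 and Et3N should give the triketo ester methyl 4-(benzyloxy)-5-[2,4-bis(benzyloxy)-5-methoxyphenyl]-2-(methoxyacetyl)-3-oxo-5-(trifluoromethylsulfonyloxy)pent-4-enoate F7, whose enol oxygen displaces triflate to close pyrone 13.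

**Further compounds**
F1 | step 9 | methyl 5-(benzyloxy)-6-[2,4-bis(benzyloxy)-5-methoxyphenyl]-2-[2-(tert-butyldimethylsilyloxy)-1-methoxyprop-1-en-1-yl]-4-oxo-4H-pyran-3-carboxylate | COC(=O)c1c(C(OC)=C(C)O[Si](C)(C)C(C)(C)C)oc(-c2cc(OC)c(OCc3ccccc3)cc2OCc2ccccc2)c(OCc2ccccc2)c1=O
F2 | step 9 | 3-(benzyloxy)-2-[2,4-bis(benzyloxy)-5-methoxyphenyl]-7-(tert-butyldimethylsilyloxy)-5-hydroxy-8-methoxy-4H-chromen-4-one | COc1cc(-c2oc3c(OC)c(O[Si](C)(C)C(C)(C)C)cc(O)c3c(=O)c2OCc2ccccc2)c(OCc2ccccc2)cc1OCc1ccccc1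
F3 | step 8 | methyl 5-(benzyloxy)-6-[2,4-bis(benzyloxy)-5-methoxyphenyl]-2-(2-hydroxy-1-methoxypropyl)-4-oxo-4H-pyran-3-carboxylate (diastereomer mixture, racemic) | COC(=O)c1c(C(OC)C(C)O)oc(-c2cc(OC)c(OCc3ccccc3)cc2OCc2ccccc2)c(OCc2ccccc2)c1=O
F4 | step 5 | tert-butyl 2-(benzyloxy)-3-[2,4-bis(benzyloxy)-5-methoxyphenyl]-3-(trifluoromethylsulfonyloxy)prop-2-enoate | COc1cc(C(OS(=O)(=O)C(F)(F)F)=C(OCc2ccccc2)C(=O)OC(C)(C)C)c(OCc2ccccc2)cc1OCc1ccccc1
F5 | step 5 | 2-(benzyloxy)-3-[2,4-bis(benzyloxy)-5-methoxyphenyl]-3-(trifluoromethylsulfonyloxy)prop-2-enoic acid | COc1cc(C(OS(=O)(=O)C(F)(F)F)=C(OCc2ccccc2)C(=O)O)c(OCc2ccccc2)cc1OCc1ccccc1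
F6 | step 5 | 2-(benzyloxy)-3-[2,4-bis(benzyloxy)-5-methoxyphenyl]-3-(trifluoromethylsulfonyloxy)prop-2-enoyl chloride | COc1cc(C(OS(=O)(=O)C(F)(F)F)=C(OCc2ccccc2)C(Cl)=O)c(OCc2ccccc2)cc1OCc1ccccc1
F7 | step 5 | methyl 4-(benzyloxy)-5-[2,4-bis(benzyloxy)-5-methoxyphenyl]-2-(methoxyacetyl)-3-oxo-5-(trifluoromethylsulfonyloxy)pent-4-enoate | COCC(=O)C(C(=O)OC)C(=O)C(OCc1ccccc1)=C(OS(=O)(=O)C(F)(F)F)c1cc(OC)c(OCc2ccccc2)cc1OCc1ccccc1
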